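**Retrosynthetic overview**
1. Atom labels follow the chromene numbering of the target: O1, C2–C4, C4a, C5 (OMe), C6 (aroyl), C7 (OH), C8 (prenyl), C8a. Ring A is C4a–C5–C6–C7–C8–C8a.
2. The dimethylpyran ring is closed last (O1–C2 and C4–C4a) with 3-methylbut-2-enal on a 3-prenyl-2,4-dihydroxy-6-methoxybenzophenone. In that precursor C4a–H is the only free ring A position and C8a–OH is the only non-chelated ring A phenol.
3. Key disconnection: ring A is not bought as a phloroglucinol but built by cutting C8–C8a and C6–C7. The run Ar–C(=O)/C6/C5(OMe)/C4a/C8a(O) of the target is the run C6/C5/C4(OMe)/C3/C2(=O) of a 6-aryl-4-methoxy-2-pyranone. C8 (with its prenyl) and C7 are Cα and C=O of methyl 5-methylhex-4-enoate.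
4. In the forward direction the ester enolate opens the pyranone and the chain recloses around the new two-carbon unit, so the pyranone is turned inside out. Its ring O and C6 become the benzophenone C=O, and the three ring A oxygens (OMe, chelated OH, free OH) come from three different functional groups.
5. Ring order: sacrificial pyranone (vinylogous aldol/lactonisation, then DDQ), then ring A, then the pyran ring. The ester comes from a Johnson–Claisen rearrangement.

Key step: step 4

Assumption: the SMILES holds no stereocentre and no stereogenic double bond, so the target is achiral and the demand for a single enantiomer does not apply. The stereocentre of the dihydropyranone made in step 2 is racemic and is erased in step 3. C8 of the open-chain intermediate of step 4 is erased on aromatisation.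

**Step 1**
Reactants: 1 2-methylbut-3-en-2-ol; 2 trimethyl orthoacetate
Product: 4 methyl 5-methylhex-4-enoate, via mixed ketene acetal 3 (not isolated)
Conditions: EtCO2H (cat.), neat, 110–140 °C, MeOH distilled off
Reagents that add atoms: none
Why: Johnson–Claisen rearrangement: acid-catalysed alcohol exchange and loss of methanol give the mixed ketene acetal 3, whose chair-like [3,3] shift forms the C–C bond at the unsubstituted vinyl terminus and leaves the trisubstituted alkene of the later prenyl group, with no stereocentre formed.

**Step 2**
Reactants: 5 methyl (E)-3-methoxybut-2-enoate; 6 4-(tert-butyldimethylsilyloxy)benzaldehyde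
Product: 8 rac-6-[4-(tert-butyldimethylsilyloxy)phenyl]-4-methoxy-5,6-dihydro-2H-pyran-2-one, via δ-hydroxy ester 7 (not isolated)
Conditions: 5, LDA, THF, −78 °C; then 6, −78 °C → rt; aq NH4Cl
Reagents that add atoms: none
Why: Vinylogous aldol addition followed by lactonisation: LDA removes a proton from the methyl group that lies cis to the ester in 5, the 3-methoxy group directs the electrophile to the γ-terminus of the dienolate (the reactivity pattern of 1,3-dialkoxy-1-silyloxybutadienes), the alkoxide of 7 closes on the cis ester with loss of methoxide, and the new stereocentre C6 is formed racemic on purpose because step 3 erases it.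

**Step 3**
Reactants: 8 rac-6-[4-(tert-butyldimethylsilyloxy)phenyl]-4-methoxy-5,6-dihydro-2H-pyran-2-one
Product: 9 6-[4-(tert-butyldimethylsilyloxy)phenyl]-4-methoxy-2H-pyran-2-one
Conditions: DDQ, 1,4-dioxane, reflux
Reagents that add atoms: none
Why: Quinone dehydrogenation: DDQ abstracts hydride from C6–H, which is benzylic to an electron-rich arene and α to the ring oxygen, loss of H-5 then gives the conjugated 2-pyranone as known for 6-substituted 4-methoxy-5,6-dihydropyranones (kavalactone type), while the aryl silyl ether and the enol ether are inert under anhydrous conditions.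

**Step 4**
Reactants: 4 methyl 5-methylhex-4-enoate; 9 6-[4-(tert-butyldimethylsilyloxy)phenyl]-4-methoxy-2H-pyran-2-one
Product: 12 [2,4-dihydroxy-6-methoxy-3-(3-methylbut-2-en-1-yl)phenyl](4-hydroxyphenyl)methanone, via open-chain diketo ester 10 (not isolated), via silyl-protected benzophenone 11 (not isolated)
Conditions: 4 (3 equiv), LDA (3 equiv), THF, −78 °C; 9, −78 → 0 °C; then NaOMe, MeOH, 50 °C; 1 M HCl, 0 °C
Reagents that add atoms: none
Why: Proposed new method: the hard, α-branched lithium enolate of 4 adds to the lactone carbonyl C2 of 9 (the future C8a), the tetrahedral adduct collapses by expelling the ring oxygen as the dienolate of an aryl ketone (C8–C8a bond, 10), and after the switch to NaOMe/MeOH the pentadienyl-type anion of 10 attacks the methyl ester carbon through C6 (C6–C7 bond), loses methoxide and tautomerises to phenol 11, whose aryl silyl ether, now para to a ketone, is cleaved by the same methoxide to give 12. The closest known reaction types are the crossed Claisen acylation of ester enolates by enol esters and lactones, the biomimetic Claisen cyclisation of 3,5,7-trioxo esters to acylphloroglucinols and the carbanion-induced ring transformations of 2-pyranones, but their union on a 6-aryl-4-methoxy-2-pyranone, in which C6 and the ring oxygen leave the ring as an aroyl group, has no direct precedent. Ring A is closed by a 6-(enolexo)-exo-trig acyl substitution, for which the C4a=C5 double bond inherited from the pyranone holds C8a and C6 cis, and the gain of aromaticity makes the closure irreversible. No stereocentre survives, since C8 of 10 becomes sp2. Site selectivity in the first bond (C2 against C4 and C6 of 9) rests on the π-donors at C4 (OMe) and C6 (ring O, 4-silyloxyphenyl), which make these two fully substituted carbons poor acceptors, and on the fact that only the C2 adduct carries a good internal leaving group, while selectivity in the second bond rests on the methyl ether at C5, which shuts off the usual lactonisation of triketo esters to 4-hydroxy-2-pyranones, and on the prenyl group at C8, which makes the competing aldol attack of C8 on the aryl ketone end in a quaternary carbon that cannot aromatise and therefore reverts. The substitution pattern of ring A follows from connectivity and not from a selective reaction: C5–OMe is the pyranone 4-OMe, C8a–OH the lactone carbonyl, C7–OH the ester carbonyl and the ketone oxygen the former ring oxygen.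

**Step 5**
Reactants: 12 [2,4-dihydroxy-6-methoxy-3-(3-methylbut-2-en-1-yl)phenyl](4-hydroxyphenyl)methanone; 13 3-methylbut-2-enal
Product: 15 vismiaphenone F, via o-quinone methide 14 (not isolated)
Conditions: ethylenediammonium diacetate (cat.), xylene, reflux
Reagents that add atoms: none
Why: Formal [3+3] chromene annulation (Knoevenagel-type condensation, then oxa-6π electrocyclisation): the iminium ion of 13 is attacked by C4a, the only unsubstituted and most electron-rich carbon of ring A, elimination gives the o-quinone methide 14 on the non-chelated C8a oxygen, and its 6π closure forms O1–C2, so that no regioisomer is possible (C7–OH has no free ortho carbon, ring B is deactivated by its para carbonyl) and no stereocentre arises.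

**Compound list**
1 | 2-methylbut-3-en-2-ol | CC(C)(O)C=C | starting material
2 | trimethyl orthoacetate | CC(OC)(OC)OC | starting material
3 | 1-methoxy-1-(2-methylbut-3-en-2-yloxy)ethene (mixed ketene acetal) | C=C(OC)OC(C)(C)C=C | intermediate
4 | methyl 5-methylhex-4-enoate | COC(=O)CCC=C(C)C | intermediate
5 | methyl (E)-3-methoxybut-2-enoate | CO/C(C)=C/C(=O)OC | starting material
6 | 4-(tert-butyldimethylsilyloxy)benzaldehyde | CC(C)(C)[Si](C)(C)Oc1ccc(C=O)cc1 | starting material
7 | methyl (E)-5-[4-(tert-butyldimethylsilyloxy)phenyl]-5-hydroxy-3-methoxypent-2-enoate (racemic, present as lithium alkoxide) | COC(=O)/C=C(/OC)CC(O)c1ccc(O[Si](C)(C)C(C)(C)C)cc1 | intermediate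
8 | rac-6-[4-(tert-butyldimethylsilyloxy)phenyl]-4-methoxy-5,6-dihydro-2H-pyran-2-one | COC1=CC(=O)OC(C1)c1ccc(O[Si](C)(C)C(C)(C)C)cc1 | intermediate
9 | 6-[4-(tert-butyldimethylsilyloxy)phenyl]-4-methoxy-2H-pyran-2-one | COC1=CC(=O)OC(=C1)c1ccc(O[Si](C)(C)C(C)(C)C)cc1 | intermediate
10 | methyl (4E)-7-[4-(tert-butyldimethylsilyloxy)phenyl]-5-methoxy-2-(3-methylbut-2-en-1-yl)-3,7-dioxohept-4-enoate (racemic at C2, present as enolate) | COC(=O)C(CC=C(C)C)C(=O)/C=C(/OC)CC(=O)c1ccc(O[Si](C)(C)C(C)(C)C)cc1 | intermediate
11 | [4-(tert-butyldimethylsilyloxy)phenyl][2,4-dihydroxy-6-methoxy-3-(3-methylbut-2-en-1-yl)phenyl]methanone | COc1cc(O)c(CC=C(C)C)c(O)c1C(=O)c1ccc(O[Si](C)(C)C(C)(C)C)cc1 | intermediate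
12 | [2,4-dihydroxy-6-methoxy-3-(3-methylbut-2-en-1-yl)phenyl](4-hydroxyphenyl)methanone | COc1cc(O)c(CC=C(C)C)c(O)c1C(=O)c1ccc(O)cc1 | intermediate
13 | 3-methylbut-2-enal | CC(C)=CC=O | starting material
14 | (Z)-o-quinone methide: 3-hydroxy-4-(4-hydroxybenzoyl)-5-methoxy-2-(3-methylbut-2-en-1-yl)-6-(3-methylbut-2-en-1-ylidene)cyclohexa-2,4-dien-1-one | O=C1/C(=C\C=C(C)C)C(OC)=C(C(=O)c2ccc(O)cc2)C(O)=C1CC=C(C)C | intermediate
15 | vismiaphenone F, [7-hydroxy-5-methoxy-2,2-dimethyl-8-(3-methylbut-2-en-1-yl)-2H-chromen-6-yl](4-hydroxyphenyl)methanone (achiral) | COc1c2c(c(CC=C(C)C)c(O)c1C(=O)c1ccc(O)cc1)OC(C)(C)C=C2 | target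

**Step count**
Total steps: 5. Longest linear sequence: 4 (steps 2, 3, 4, 5). Step 1 is a one-step side branch.

**Steps most likely to fail**

1. Step 4 (proposed new method).
   - Risk: the enolate may enter the pyranone at C4 (addition, then elimination of methoxide) or at C6 instead of the lactone carbonyl. It may also only be consumed by proton transfer and self-condensation, or the opened chain may stall before the second C–C bond forms.
   - Fallback (known chemistry, gives up the de novo construction of ring A): it sets out from 1 and comes back at 12. Commercial 5-methoxyresorcinol is acylated with commercial 4-hydroxybenzoic acid (BF3·OEt2, heat, Friedel–Crafts acylation) to (2,4-dihydroxy-6-methoxyphenyl)(4-hydroxyphenyl)methanone F1. This is then C-prenylated between its two ring A hydroxyl groups with 1 and BF3·OEt2 in dioxane at room temperature to give 12. Positional isomers would have to be removed at both stages, which is the problem the main route avoids.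

2. Step 2.
   - Risk: the dienolate may react through its α-carbon (poor γ-selectivity), or the aldolate may fail to lactonise after loss of the double-bond geometry.
   - Fallback: it sets out from 6 and comes back at 8. Compound 6 is added to the lithium dienolate of commercial 2,2,6-trimethyl-4H-1,3-dioxin-4-one (LDA, THF, −78 °C, γ-selective vinylogous aldol) to give 6-{2-[4-(tert-butyldimethylsilyloxy)phenyl]-2-hydroxyethyl}-2,2-dimethyl-4H-1,3-dioxin-4-one F2. Heating in toluene releases the acylketene, which is trapped by its own hydroxyl group as 6-[4-(tert-butyldimethylsilyloxy)phenyl]-4-hydroxy-5,6-dihydro-2H-pyran-2-one F3. O-Methylation (Me2SO4, K2CO3, acetone) gives 8.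

3. Step 5.
   - Risk: condensation at the flanked C4a may be slow, the enal may self-condense, or the C8 prenyl group may cyclise thermally or under acid onto a neighbouring hydroxyl group.
   - Fallback (ether formation and sigmatropic shift in place of condensation): it sets out from 11 and comes back at 15. Compound 11 is isolated when the methoxide stage of step 4 is replaced by DBU in THF.
   - The non-chelated C8a–OH of 11 is alkylated with 3-chloro-3-methylbut-1-yne (CuCl2 cat., DBU, MeCN, 0 °C) to [4-(tert-butyldimethylsilyloxy)phenyl][2-hydroxy-6-methoxy-3-(3-methylbut-2-en-1-yl)-4-(2-methylbut-3-yn-2-yloxy)phenyl]methanone F4.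
   - Heating in N,N-diethylaniline triggers aromatic Claisen rearrangement to the only free ortho carbon, then a [1,5]-H shift and oxa-6π closure, giving O-silyl vismiaphenone F F5. TBAF in THF then gives 15.

**Further compounds**
F1 | step 4 | (2,4-dihydroxy-6-methoxyphenyl)(4-hydroxyphenyl)methanone | COc1cc(O)cc(O)c1C(=O)c1ccc(O)cc1
F2 | step 2 | 6-{2-[4-(tert-butyldimethylsilyloxy)phenyl]-2-hydroxyethyl}-2,2-dimethyl-4H-1,3-dioxin-4-one (racemic) | CC1(C)OC(=O)C=C(CC(O)c2ccc(O[Si](C)(C)C(C)(C)C)cc2)O1
F3 | step 2 | 6-[4-(tert-butyldimethylsilyloxy)phenyl]-4-hydroxy-5,6-dihydro-2H-pyran-2-one (racemic) | OC1=CC(=O)OC(C1)c1ccc(O[Si](C)(C)C(C)(C)C)cc1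
F4 | step 5 | [4-(tert-butyldimethylsilyloxy)phenyl][2-hydroxy-6-methoxy-3-(3-methylbut-2-en-1-yl)-4-(2-methylbut-3-yn-2-yloxy)phenyl]methanone | COc1cc(OC(C)(C)C#C)c(CC=C(C)C)c(O)c1C(=O)c1ccc(O[Si](C)(C)C(C)(C)C)cc1
F5 | step 5 | O-silyl vismiaphenone F, [4-(tert-butyldimethylsilyloxy)phenyl][7-hydroxy-5-methoxy-2,2-dimethyl-8-(3-methylbut-2-en-1-yl)-2H-chromen-6-yl]methanone | COc1c2c(c(CC=C(C)C)c(O)c1C(=O)c1ccc(O[Si](C)(C)C(C)(C)C)cc1)OC(C)(C)C=C2
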